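**Strategy.** With C6 at the ketone level, the ring path C6–C7–C8–C9–C10=C1 is a 5-en-1-one, and the cis C4=C5 alkene of the ten-membered ring can be the double bond of a cyclohexene built from C1–C6. Everything therefore rests on reconnecting C1–C6 while cutting C8–C9. Anionic oxy-Cope rearrangement of a cis-1-(E-2-silylvinyl)-6-(E-1-alkoxyprop-1-en-2-yl)cyclohex-2-enol expands the six-membered ring to the cyclodecadienone in one operation: it forms C8–C9, sets C8 (as C–Si, a masked hydroxyl) and C9 (as a PMB ether), and creates the Z C1=C10 alkene. The precursor carries O3 as a silyl ether and an oxidisable benzyldimethylsilyl group on C8.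

Key step: step 12

Remark: atoms carry the numbering of the target (ring C1–C10, lactone C11–C13, C14 on C10, C15 on C4) unless a name says otherwise. The target is taken as drawn: 3S,6R,7R,8R,9R, (2R,3R)-epoxy ester, Z alkenes at C1=C10 and C4=C5. The geometry at C7 is constant from step 13 on, although its CIP letter changes with the groups on O6 and C8.

Remark: 1,4-dioxaspiro[4.5]dec-6-en-8-one, ethynylmagnesium bromide solution and the reagents named are assumed to be purchasable.

Step 1
Reactants: 1 1,4-dioxaspiro[4.5]dec-6-en-8-one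
Product: 2 7-iodo-1,4-dioxaspiro[4.5]dec-6-en-8-one
Conditions: I2, pyridine, CH2Cl2, 0 → 25 °C
Reagents that add atoms: iodine, II
Why: α-Iodination of an enone (conjugate addition of pyridine, iodination of the enolate, loss of pyridine) should put iodine on the α-carbon, the future C4, without disturbing the ketal.

Step 2
Reactants: 2 7-iodo-1,4-dioxaspiro[4.5]dec-6-en-8-one
Product: 3 7-methyl-1,4-dioxaspiro[4.5]dec-6-en-8-one
Conditions: MeZnCl, Pd(PPh3)4 (cat.), THF, 25 °C
Reagents that add atoms: methylzinc chloride, C[Zn]Cl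
Why: Negishi coupling of the α-iodoenone under zerovalent palladium installs the C15 methyl on C4; the organozinc halide does not add to the ketone.

Step 3
Reactants: 3 7-methyl-1,4-dioxaspiro[4.5]dec-6-en-8-one
Product: 4 (S)-7-methyl-1,4-dioxaspiro[4.5]dec-6-en-8-ol
Conditions: (R)-2-methyl-CBS-oxazaborolidine (cat.), BH3·SMe2, THF, −40 °C; then H2O
Reagents that add atoms: none
Why: Corey–Bakshi–Shibata reduction: the ketone binds to the catalyst with its larger, α-branched alkenyl flank turned away, so hydride from the coordinated borane should reach one face only and set the future C3 as S.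

Step 4
Reactants: 4 (S)-7-methyl-1,4-dioxaspiro[4.5]dec-6-en-8-ol
Product: 5 (S)-8-(tert-butyldimethylsilyloxy)-7-methyl-1,4-dioxaspiro[4.5]dec-6-ene
Conditions: TBSCl, imidazole, DMF, 25 °C
Reagents that add atoms: tert-butyldimethylsilyl chloride, CC(C)(C)[Si](C)(C)Cl
Why: Routine silylation of a secondary allylic alcohol; the bulky ether resists the bases used later and will sit pseudo-axial next to the C4 methyl.

Step 5
Reactants: 5 (S)-8-(tert-butyldimethylsilyloxy)-7-methyl-1,4-dioxaspiro[4.5]dec-6-ene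
Product: 6 (S)-4-(tert-butyldimethylsilyloxy)-3-methylcyclohex-2-en-1-one
Conditions: pyridinium p-toluenesulfonate (cat.), acetone/H2O, 40 °C
Reagents that add atoms: water, O
Why: Mild acid-catalysed hydrolysis of the allylic ketal unveils the C6 carbonyl in conjugation with C4=C5, while the silyl ether is stable to the weak acid.

Step 6
Reactants: 7 4-methoxybenzyl alcohol
Product: 10 4-methoxybenzyl prop-1-ynyl ether, via dichlorovinyl ether 8 (not isolated), via lithium alkynyl ether 9 (not isolated)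
Conditions: KH, THF, 0 °C; Cl2C=CHCl, 25 °C; then n-BuLi, −78 → −40 °C; then MeI, DMPU, −78 → 20 °C
Reagents that add atoms: trichloroethylene, ClC=C(Cl)Cl; methyl iodide, CI
Why: Alkynyl ether synthesis from trichloroethylene: the alkoxide adds to dichloroacetylene formed in situ, butyllithium then removes HCl and exchanges the second chlorine, and the lithium alkynyl ether is methylated on carbon, which assembles C9, C10 and C14 with O9 in place.

Step 7
Reactants: 10 4-methoxybenzyl prop-1-ynyl ether
Product: 12 (E)-2-bromo-1-(4-methoxybenzyloxy)prop-1-ene, via alkenylzirconocene 11 (not isolated)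
Conditions: Cp2Zr(H)Cl, THF, 20 °C; then N-bromosuccinimide, 0 °C
Reagents that add atoms: N-bromosuccinimide, BrN1C(=O)CCC1=O
Why: Hydrozirconation is a syn addition that should put hydrogen on the oxygen-bearing carbon and zirconium on the methyl-bearing one, and bromination with retention then gives the E isomer, in which bromine (the place of C1) is trans to the PMB-oxy group.

Step 8
Reactants: 6 (S)-4-(tert-butyldimethylsilyloxy)-3-methylcyclohex-2-en-1-one; 12 (E)-2-bromo-1-(4-methoxybenzyloxy)prop-1-ene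
Product: 14 (4S,6R)-4-(tert-butyldimethylsilyloxy)-6-[(E)-1-(4-methoxybenzyloxy)prop-1-en-2-yl]-3-methylcyclohex-2-en-1-one, via lithium dienolate 13 (not isolated)
Conditions: LiN(SiMe3)2, THF, −78 °C; then 12, Pd2(dba)3 (cat.), [HP(t-Bu)3]BF4 (cat.), −78 → 25 °C
Reagents that add atoms: none
Why: Palladium-catalysed α-alkenylation of a ketone enolate: the kinetic cross-conjugated enolate (deprotonation at C1) couples with the alkenyl bromide with retention of the E geometry, and the C1–C10 bond should form trans to the pseudo-axial C3 silyloxy group, which is also the more stable epimer.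

Step 9
Reactants: 15 ethynylmagnesium bromide
Product: 16 benzyl(ethynyl)dimethylsilane
Conditions: BnMe2SiCl, THF, 0 → 25 °C
Reagents that add atoms: benzylchlorodimethylsilane, C[Si](C)(Cl)Cc1ccccc1
Why: Substitution at silicon by the alkynyl Grignard reagent gives the C7–C8 unit; the benzyldimethylsilyl group is chosen because fluoride and basic peroxide can later turn it into a hydroxyl without electrophilic reagents that would attack the trisubstituted alkenes.

Step 10
Reactants: 14 (4S,6R)-6-alkenyl enone; 16 benzyl(ethynyl)dimethylsilane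
Product: 18 (1S,4S,6R)-1-[(benzyldimethylsilyl)ethynyl]-4-(tert-butyldimethylsilyloxy)-6-[(E)-1-(4-methoxybenzyloxy)prop-1-en-2-yl]-3-methylcyclohex-2-en-1-ol, via lithium acetylide 17 (not isolated)
Conditions: 16, n-BuLi, THF, −78 °C; then 14, −78 °C; then H2O
Reagents that add atoms: none
Why: 1,2-Addition of a lithium acetylide to the enone carbonyl: the slim, weakly basic nucleophile should attack axially, anti to the axial C1 hydrogen of the half-chair that has the alkoxypropenyl group equatorial, which places the alkyne cis to that group and sets C6.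

Step 11
Reactants: 18 propargylic alcohol
Product: 19 (1S,4S,6R)-1-[(E)-2-(benzyldimethylsilyl)ethenyl]-4-(tert-butyldimethylsilyloxy)-6-[(E)-1-(4-methoxybenzyloxy)prop-1-en-2-yl]-3-methylcyclohex-2-en-1-ol (cyclohexenol numbering; the two alkenyl groups cis)
Conditions: NaAlH2(OCH2CH2OMe)2, THF, 0 → 25 °C; then aq. potassium sodium tartrate
Reagents that add atoms: none
Why: Alkoxide-directed trans-hydroalumination of a propargylic alcohol followed by protonolysis gives the E alkene only, here the E vinylsilane, and leaves the enol ether, the ring alkene and both silyl groups alone.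

Step 12
Reactants: 19 cis-dialkenylcyclohexenol
Product: 22 (1(10)Z,4Z,3S,8R,9R)-8-(benzyldimethylsilyl)-3-(tert-butyldimethylsilyloxy)-9-(4-methoxybenzyloxy)-4,10-dimethylcyclodeca-1(10),4-dien-6-one, via potassium alkoxide 20 (not isolated), via potassium enolate 21 (not isolated)
Conditions: KN(SiMe3)2, 18-crown-6, THF, 0 → 25 °C; then AcOH, THF, −78 °C
Reagents that add atoms: none
Why: KN(SiMe3)2 with 18-crown-6 forms the bare tertiary alkoxide 20, whose oxyanion weakens the C1–C6 bond, and a concerted [3,3]-sigmatropic shift through the chair array C8=C7–C6–C1–C10=C9 gives enolate 21, which is protonated on C7; the closest known reaction is the anionic oxy-Cope ring expansion of 1,2-dialkenylcycloalkanols to cyclodec-5-enones. The ten-membered ring is not closed end to end: it arises by bond exchange, C8–C9 forming as C1–C6 breaks, so the cyclohexene grows by four atoms and its cis C4=C5 alkene is carried over unchanged. C8 and C9 are set by the geometry of the two E alkenes, which place the silyl and the PMB-oxy group equatorial on the chair, and by suprafacial bonding at both termini, which should give the 8R,9R pair with silicon holding the place of O8. The selectivity needed is for the chair in which the C1–C2 bond is axial, since this chair alone gives the Z C1=C10 alkene, over the ring-flipped chair that gives the E alkene and the opposite sense at C8 and C9. The cis relation of the two alkenyl groups makes that chair available, and the substrate favours it because it keeps the alkoxypropenyl group equatorial and the C3 silyloxy group pseudo-axial, clear of the C4 methyl, and because an equatorial C2 would press against the C14 methyl. Silicon on C8 is also what lets the enolate survive, since a β-oxygen there would be expelled.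

Step 13
Reactants: 22 cyclodecadienone
Product: 24 ethyl 2-[(1(10)Z,4Z,3S,7S,8R,9R)-8-(benzyldimethylsilyl)-3-(tert-butyldimethylsilyloxy)-9-(4-methoxybenzyloxy)-4,10-dimethyl-6-oxocyclodeca-1(10),4-dien-7-yl]acetate, via lithium enolate 23 (not isolated)
Conditions: LiN(SiMe3)2, THF, −78 °C; then ICH2CO2Et, DMPU, −78 → −30 °C
Reagents that add atoms: ethyl iodoacetate, CCOC(=O)CI
Why: Kinetic deprotonation of the enone at C7 regenerates the enolate with O6 cis to C8, in which allylic strain holds H8 in the enolate plane and the C8–C9 ring bond covers the inner face, so the iodoacetate should alkylate C7 from the periphery and give the configuration of the target (enolate alkylation).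

Step 14
Reactants: 24 keto ester
Product: 26 2-[(1(10)Z,4Z,3S,6S,7S,8R,9R)-8-(benzyldimethylsilyl)-3-(tert-butyldimethylsilyloxy)-6-hydroxy-9-(4-methoxybenzyloxy)-4,10-dimethylcyclodeca-1(10),4-dien-7-yl]acetic acid, via hydroxy ester 25 (not isolated)
Conditions: NaBH4, CeCl3·7H2O, MeOH, −40 °C; then LiOH, THF/H2O, 20 °C; then aq. HCl to pH 5, 0 °C
Reagents that add atoms: lithium hydroxide, [Li+].[OH-]
Why: Luche 1,2-reduction of the enone, in which hydride should enter from the outer face, anti to the C7–C8 bond (Felkin–Anh), and give the 6S alcohol (epimeric to the target at C6) before C7 can epimerise, followed by saponification of the ethyl ester.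

Step 15
Reactants: 26 6S hydroxy acid
Product: 27 (3S,6R,7S,8R,9R)-8-(benzyldimethylsilyl)-3-(tert-butyldimethylsilyloxy)-9-(4-methoxybenzyloxy)-13-norgermacra-1(10)Z,4Z-dien-12,6-olide (trans-fused γ-lactone with C11 as CH2)
Conditions: PPh3, DIAD, THF (dilute), 0 °C
Reagents that add atoms: none
Why: Mitsunobu lactonisation: the carboxylate displaces the activated allylic C6 oxygen in a 5-exo SN2 closure with inversion, which sets C6 as R and the trans ring fusion; only O6 can close because C8 still carries silicon.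

Step 16
Reactants: 27 silyl lactone
Product: 29 (3S,6R,7R,8R,9R)-3,8-dihydroxy-9-(4-methoxybenzyloxy)-13-norgermacra-1(10)Z,4Z-dien-12,6-olide, via fluorosilane 28 (not isolated)
Conditions: Bu4NF, THF, 0 → 25 °C; then KHCO3, 30% H2O2, MeOH, 25 °C
Reagents that add atoms: hydrogen peroxide, OO
Why: Tamao oxidation of a benzyldimethylsilyl group: fluoride cleaves the benzyl–silicon bond (and the C3 silyl ether), and buffered peroxide then moves C8 from silicon to oxygen with retention, without electrophiles that would attack the two trisubstituted alkenes; the C9 ether is too poor a leaving group for Peterson-type elimination.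

Step 17
Reactants: 29 lactone diol
Product: 30 (3S,6R,7S,8R,9R)-9-(4-methoxybenzyloxy)-3,8-bis(triethylsilyloxy)-13-norgermacra-1(10)Z,4Z-dien-12,6-olide
Conditions: Et3SiOTf, 2,6-lutidine, CH2Cl2, −78 → 0 °C
Reagents that add atoms: triethylsilyl trifluoromethanesulfonate, CC[Si](CC)(CC)OS(=O)(=O)C(F)(F)F
Why: A silyl triflate with a hindered base silylates both secondary hydroxyls, the crowded C8 one included, so that no alkoxide can attack the lactone carbonyl in the next step.

Step 18
Reactants: 30 bis-silyl lactone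
Product: 34 (3S,6R,7S,8R,9R)-9-(4-methoxybenzyloxy)-3,8-bis(triethylsilyloxy)germacra-1(10)Z,4Z,11(13)-trien-12,6-olide, via lactone enolate 31 (not isolated), via Mannich base 32 (not isolated), via ammonium iodide 33 (not isolated)
Conditions: LiN(iPr)2, THF, −78 °C; CH2=NMe2+ I−, −78 → 25 °C; then MeI, MeOH, 25 °C; then aq. NaHCO3, CH2Cl2
Reagents that add atoms: dimethylmethyleneiminium iodide, C=[N+](C)C.[I-]
Why: α-Methylenation of a lactone by the Mannich route: the lithium enolate is aminomethylated at C11, and quaternisation followed by mild base brings about Hofmann-type elimination to the exocyclic C11=C13 alkene, which also removes the passing stereocentre at C11.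

Step 19
Reactants: 34 α-methylene lactone
Product: 35 (3S,6R,7S,8R,9R)-9-hydroxy-3,8-bis(triethylsilyloxy)germacra-1(10)Z,4Z,11(13)-trien-12,6-olide
Conditions: DDQ, CH2Cl2/pH 7 phosphate buffer, 0 °C
Reagents that add atoms: none
Why: Oxidative cleavage of the PMB ether through its benzylic oxocarbenium ion frees O9, and the buffer keeps the silyl ethers and the acid-sensitive 1(10),4-diene intact.

Step 20
Reactants: 36 angelic acid
Product: 37 (Z)-2-methylbut-2-en-1-ol
Conditions: LiAlH4, Et2O, 0 °C; then aq. potassium sodium tartrate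
Reagents that add atoms: none
Why: Hydride reduction of the acid to the allylic alcohol at low temperature leaves the Z trisubstituted alkene unreduced and unisomerised.

Step 21
Reactants: 37 (Z)-2-methylbut-2-en-1-ol
Product: 38 [(2S,3R)-2,3-dimethyloxiran-2-yl]methanol
Conditions: Ti(OiPr)4 (cat.), L-(+)-diethyl tartrate (cat.), t-BuOOH, 4 Å molecular sieves, CH2Cl2, −20 °C
Reagents that add atoms: tert-butyl hydroperoxide, CC(C)(C)OO
Why: Katsuki–Sharpless asymmetric epoxidation: with the L-(+)-tartrate the titanium-bound hydroperoxide should deliver oxygen to the face that gives the (2S,3R)-epoxy alcohol, the Z alkene fixing the cis relation of C1 and C4 of the acid unit.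

Step 22
Reactants: 38 epoxy alcohol
Product: 39 (2R,3R)-2,3-dimethyloxirane-2-carboxylic acid
Conditions: TEMPO (cat.), PhI(OAc)2, MeCN/H2O, 25 °C
Reagents that add atoms: water, O
Why: Nitroxyl-catalysed oxidation takes the primary alcohol through the aldehyde hydrate to the acid without opening the epoxide; the descriptor at C2 changes only because the CIP priorities change.

Step 23
Reactants: 35 C9 alcohol; 39 (2R,3R)-epoxy acid
Product: 41 (3S,6R,7S,8R,9R)-9-[(2R,3R)-2,3-dimethyloxirane-2-carbonyloxy]-3,8-bis(triethylsilyloxy)germacra-1(10)Z,4Z,11(13)-trien-12,6-olide, via mixed anhydride 40 (not isolated)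
Conditions: 39, 2,4,6-trichlorobenzoyl chloride, Et3N, THF, 25 °C; then 35, DMAP, toluene, 25 → 40 °C
Reagents that add atoms: none
Why: Yamaguchi esterification: DMAP attacks the mixed anhydride at the less shielded epoxy-acyl carbonyl and the acylpyridinium acylates O9; the acid has no α-hydrogen to epimerise, and O8 is silylated, so the acyl group cannot migrate.

Step 24
Reactants: 41 bis-silyl ester
Product: 42 (3S,6R,7R,8R,9R)-3,8-dihydroxy-9-[(2R,3R)-2,3-dimethyloxirane-2-carbonyloxy]germacra-1(10)Z,4Z,11(13)-trien-12,6-olide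
Conditions: HF·pyridine, pyridine, THF, 0 → 25 °C
Reagents that add atoms: none
Why: Buffered hydrogen fluoride cleaves both triethylsilyl ethers under weakly acidic conditions, which avoids the alkoxide-driven acyl and lactone migrations that a basic fluoride source could cause around O8.

Step 25
Reactants: 42 3,8-diol
Product: 43 CNP0137407.10, (3S,6R,7R,8R,9R)-3-acetoxy-8-hydroxy-9-[(2R,3R)-2,3-dimethyloxirane-2-carbonyloxy]germacra-1(10)Z,4Z,11(13)-trien-12,6-olide
Conditions: Ac2O (1 equiv), pyridine, CH2Cl2, 0 °C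
Reagents that add atoms: acetic anhydride, CC(=O)OC(C)=O
Why: Acetylation with one equivalent of anhydride should take place at the allylic C3 hydroxyl, because the C8 hydroxyl is flanked by the lactone ring fusion and by the bulky C9 ester and is far more hindered.

**Compound list**

1 | 1,4-dioxaspiro[4.5]dec-6-en-8-one | O=C1CCC2(OCCO2)C=C1 | starting material
2 | 7-iodo-1,4-dioxaspiro[4.5]dec-6-en-8-one | O=C1CCC2(OCCO2)C=C1I | intermediate
3 | 7-methyl-1,4-dioxaspiro[4.5]dec-6-en-8-one | O=C1CCC2(OCCO2)C=C1C | intermediate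
4 | (S)-7-methyl-1,4-dioxaspiro[4.5]dec-6-en-8-ol | C12(OCCO2)C=C(C)[C@@H](O)CC1 | intermediate
5 | (S)-8-(tert-butyldimethylsilyloxy)-7-methyl-1,4-dioxaspiro[4.5]dec-6-ene | C12(OCCO2)C=C(C)[C@@H](O[Si](C)(C)C(C)(C)C)CC1 | intermediate
6 | (S)-4-(tert-butyldimethylsilyloxy)-3-methylcyclohex-2-en-1-one | O=C1C=C(C)[C@@H](O[Si](C)(C)C(C)(C)C)CC1 | intermediate
7 | 4-methoxybenzyl alcohol | COc1ccc(CO)cc1 | starting material
8 | (E)-1,2-dichlorovinyl 4-methoxybenzyl ether | COc1ccc(CO/C(Cl)=C\Cl)cc1 | intermediate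
9 | lithium (4-methoxybenzyloxy)acetylide | [Li]C#COCc1ccc(OC)cc1 | intermediate
10 | 4-methoxybenzyl prop-1-ynyl ether | CC#COCc1ccc(OC)cc1 | intermediate
11 | chlorobis(cyclopentadienyl)[(E)-1-(4-methoxybenzyloxy)prop-1-en-2-yl]zirconium | COc1ccc(CO/C=C(\C)[Zr](Cl)(C2C=CC=C2)C2C=CC=C2)cc1 | intermediate
12 | (E)-2-bromo-1-(4-methoxybenzyloxy)prop-1-ene | COc1ccc(CO/C=C(\C)Br)cc1 | intermediate
13 | cross-conjugated lithium dienolate of 6 (deprotonated at C1) | [Li+].[O-]C1=CC[C@H](O[Si](C)(C)C(C)(C)C)C(C)=C1 | intermediate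
14 | (4S,6R)-4-(tert-butyldimethylsilyloxy)-6-[(E)-1-(4-methoxybenzyloxy)prop-1-en-2-yl]-3-methylcyclohex-2-en-1-one | O=C1C=C(C)[C@@H](O[Si](C)(C)C(C)(C)C)C[C@@H]1/C(C)=C/OCc1ccc(OC)cc1 | intermediate
15 | ethynylmagnesium bromide | C#C[Mg]Br | starting material
16 | benzyl(ethynyl)dimethylsilane | C#C[Si](C)(C)Cc1ccccc1 | intermediate
17 | lithium (benzyldimethylsilyl)acetylide | [Li]C#C[Si](C)(C)Cc1ccccc1 | intermediate
18 | (1S,4S,6R)-1-[(benzyldimethylsilyl)ethynyl]-4-(tert-butyldimethylsilyloxy)-6-[(E)-1-(4-methoxybenzyloxy)prop-1-en-2-yl]-3-methylcyclohex-2-en-1-ol | O[C@@]1(C#C[Si](C)(C)Cc2ccccc2)C=C(C)[C@@H](O[Si](C)(C)C(C)(C)C)C[C@@H]1/C(C)=C/OCc1ccc(OC)cc1 | intermediate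
19 | (1S,4S,6R)-1-[(E)-2-(benzyldimethylsilyl)ethenyl]-4-(tert-butyldimethylsilyloxy)-6-[(E)-1-(4-methoxybenzyloxy)prop-1-en-2-yl]-3-methylcyclohex-2-en-1-ol | O[C@@]1(/C=C/[Si](C)(C)Cc2ccccc2)C=C(C)[C@@H](O[Si](C)(C)C(C)(C)C)C[C@@H]1/C(C)=C/OCc1ccc(OC)cc1 | intermediate
20 | potassium alkoxide of 19 | [K+].[O-][C@@]1(/C=C/[Si](C)(C)Cc2ccccc2)C=C(C)[C@@H](O[Si](C)(C)C(C)(C)C)C[C@@H]1/C(C)=C/OCc1ccc(OC)cc1 | intermediate
21 | potassium enolate of 22 (C6=C7, O6 cis to C8) | [K+].[O-]/C1=C\[C@@H]([Si](C)(C)Cc2ccccc2)[C@H](OCc2ccc(OC)cc2)/C(C)=C\C[C@H](O[Si](C)(C)C(C)(C)C)/C(C)=C\1 | intermediate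
22 | (1(10)Z,4Z,3S,8R,9R)-8-(benzyldimethylsilyl)-3-(tert-butyldimethylsilyloxy)-9-(4-methoxybenzyloxy)-4,10-dimethylcyclodeca-1(10),4-dien-6-one | O=C1/C=C(/C)[C@@H](O[Si](C)(C)C(C)(C)C)C/C=C(/C)[C@@H](OCc2ccc(OC)cc2)[C@H]([Si](C)(C)Cc2ccccc2)C1 | intermediate
23 | lithium enolate of 22 (C6=C7, O6 cis to C8) | [Li+].[O-]/C1=C\[C@@H]([Si](C)(C)Cc2ccccc2)[C@H](OCc2ccc(OC)cc2)/C(C)=C\C[C@H](O[Si](C)(C)C(C)(C)C)/C(C)=C\1 | intermediate
24 | ethyl 2-[(3S,7S,8R,9R)-8-(benzyldimethylsilyl)-3-(tert-butyldimethylsilyloxy)-9-(4-methoxybenzyloxy)-4,10-dimethyl-6-oxocyclodeca-1(10),4-dien-7-yl]acetate | O=C1/C=C(/C)[C@@H](O[Si](C)(C)C(C)(C)C)C/C=C(/C)[C@@H](OCc2ccc(OC)cc2)[C@H]([Si](C)(C)Cc2ccccc2)[C@H]1CC(=O)OCC | intermediate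
25 | (6S)-hydroxy ester from 24 (3S,6S,7S,8R,9R) | O[C@H]1/C=C(/C)[C@@H](O[Si](C)(C)C(C)(C)C)C/C=C(/C)[C@@H](OCc2ccc(OC)cc2)[C@H]([Si](C)(C)Cc2ccccc2)[C@H]1CC(=O)OCC | intermediate
26 | (6S)-hydroxy acid (3S,6S,7S,8R,9R) | O[C@H]1/C=C(/C)[C@@H](O[Si](C)(C)C(C)(C)C)C/C=C(/C)[C@@H](OCc2ccc(OC)cc2)[C@H]([Si](C)(C)Cc2ccccc2)[C@H]1CC(O)=O | intermediate
27 | (3S,6R,7S,8R,9R)-8-(benzyldimethylsilyl)-3-(tert-butyldimethylsilyloxy)-9-(4-methoxybenzyloxy)-13-norgermacra-1(10)Z,4Z-dien-12,6-olide | C1C(=O)O[C@@H]2/C=C(/C)[C@@H](O[Si](C)(C)C(C)(C)C)C/C=C(/C)[C@@H](OCc3ccc(OC)cc3)[C@H]([Si](C)(C)Cc3ccccc3)[C@@H]12 | intermediate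
28 | 8-(fluorodimethylsilyl)-3-hydroxy lactone | C1C(=O)O[C@@H]2/C=C(/C)[C@@H](O)C/C=C(/C)[C@@H](OCc3ccc(OC)cc3)[C@H]([Si](C)(C)F)[C@@H]12 | intermediate
29 | (3S,6R,7R,8R,9R)-3,8-dihydroxy-9-(4-methoxybenzyloxy)-13-norgermacra-1(10)Z,4Z-dien-12,6-olide | C1C(=O)O[C@@H]2/C=C(/C)[C@@H](O)C/C=C(/C)[C@@H](OCc3ccc(OC)cc3)[C@H](O)[C@@H]12 | intermediate
30 | (3S,6R,7S,8R,9R)-9-(4-methoxybenzyloxy)-3,8-bis(triethylsilyloxy)-13-norgermacra-1(10)Z,4Z-dien-12,6-olide | C1C(=O)O[C@@H]2/C=C(/C)[C@@H](O[Si](CC)(CC)CC)C/C=C(/C)[C@@H](OCc3ccc(OC)cc3)[C@H](O[Si](CC)(CC)CC)[C@@H]12 | intermediate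
31 | lithium enolate of lactone 30 (C11=C12) | [Li+].C1=C([O-])O[C@@H]2/C=C(/C)[C@@H](O[Si](CC)(CC)CC)C/C=C(/C)[C@@H](OCc3ccc(OC)cc3)[C@H](O[Si](CC)(CC)CC)[C@@H]12 | intermediate
32 | 11-(dimethylaminomethyl) lactone (C11 epimers) | CN(C)CC1C(=O)O[C@@H]2/C=C(/C)[C@@H](O[Si](CC)(CC)CC)C/C=C(/C)[C@@H](OCc3ccc(OC)cc3)[C@H](O[Si](CC)(CC)CC)[C@@H]12 | intermediate
33 | 11-(trimethylammoniomethyl) lactone iodide | [I-].C[N+](C)(C)CC1C(=O)O[C@@H]2/C=C(/C)[C@@H](O[Si](CC)(CC)CC)C/C=C(/C)[C@@H](OCc3ccc(OC)cc3)[C@H](O[Si](CC)(CC)CC)[C@@H]12 | intermediate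
34 | (3S,6R,7S,8R,9R)-9-(4-methoxybenzyloxy)-3,8-bis(triethylsilyloxy)germacra-1(10)Z,4Z,11(13)-trien-12,6-olide | C=C1C(=O)O[C@@H]2/C=C(/C)[C@@H](O[Si](CC)(CC)CC)C/C=C(/C)[C@@H](OCc3ccc(OC)cc3)[C@H](O[Si](CC)(CC)CC)[C@@H]12 | intermediate
35 | (3S,6R,7S,8R,9R)-9-hydroxy-3,8-bis(triethylsilyloxy)germacra-1(10)Z,4Z,11(13)-trien-12,6-olide | C=C1C(=O)O[C@@H]2/C=C(/C)[C@@H](O[Si](CC)(CC)CC)C/C=C(/C)[C@@H](O)[C@H](O[Si](CC)(CC)CC)[C@@H]12 | intermediate
36 | angelic acid, (Z)-2-methylbut-2-enoic acid | C/C=C(/C)C(O)=O | starting material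
37 | (Z)-2-methylbut-2-en-1-ol | C/C=C(/C)CO | intermediate
38 | [(2S,3R)-2,3-dimethyloxiran-2-yl]methanol | OC[C@]1(C)O[C@@H]1C | intermediate
39 | (2R,3R)-2,3-dimethyloxirane-2-carboxylic acid | OC(=O)[C@]1(C)O[C@@H]1C | intermediate
40 | mixed anhydride of 39 with 2,4,6-trichlorobenzoic acid | O=C(OC(=O)[C@]1(C)O[C@@H]1C)c1c(Cl)cc(Cl)cc1Cl | intermediate
41 | (3S,6R,7S,8R,9R)-9-[(2R,3R)-2,3-dimethyloxirane-2-carbonyloxy]-3,8-bis(triethylsilyloxy)germacra-1(10)Z,4Z,11(13)-trien-12,6-olide | C=C1C(=O)O[C@@H]2/C=C(/C)[C@@H](O[Si](CC)(CC)CC)C/C=C(/C)[C@@H](OC(=O)[C@]3(C)O[C@@H]3C)[C@H](O[Si](CC)(CC)CC)[C@@H]12 | intermediate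
42 | (3S,6R,7R,8R,9R)-3,8-dihydroxy-9-[(2R,3R)-2,3-dimethyloxirane-2-carbonyloxy]germacra-1(10)Z,4Z,11(13)-trien-12,6-olide | C=C1C(=O)O[C@@H]2/C=C(/C)[C@@H](O)C/C=C(/C)[C@@H](OC(=O)[C@]3(C)O[C@@H]3C)[C@H](O)[C@@H]12 | intermediate
43 | CNP0137407.10 | C=C1C(=O)O[C@@H]2/C=C(/C)[C@@H](OC(C)=O)C/C=C(/C)[C@@H](OC(=O)[C@]3(C)O[C@@H]3C)[C@H](O)[C@@H]12 | target

**Count and risks**

Total step count: 25. Longest linear sequence: 19 steps (steps 1–5, 8, 10–19, 23–25).

The three steps most likely to fail:

1. Step 12 (key step). Part of the alkoxide may rearrange through the ring-flipped chair, which would deliver the E C1=C10 alkene. The strongly basic medium may also divert the alkoxide or the enolate before protonation, by transfer of the C3 silyl group to O6 or by equilibration of the enolate towards C3 or C15. The fallback is the neutral, thermal form of the same shift (siloxy-Cope), which sets out from 19. N-(Trimethylsilyl)imidazole in CH2Cl2 should cap the tertiary alcohol as the trimethylsilyl ether F1. Heating F1 in degassed decalin at 180–200 °C should give the ring-expanded trimethylsilyl enol ether F2 with no anion present, under the same ring-borne control (equatorial alkoxypropenyl, pseudo-axial O3). K2CO3 in MeOH at 0 °C then cleaves the enol ether, and the route is rejoined at 22.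

2. Step 8. Oxidative addition of the electron-rich bromo enol ether may be slow, the product may be deprotonated by unreacted enolate, and the β,γ-alkene may drift into conjugation. The fallback reverses the polarity of the coupling and sets out from 6. LiN(SiMe3)2 and Me3SiCl should give the cross-conjugated trimethylsilyl dienol ether F3, and N-bromosuccinimide the α′-bromo enone F4 as both C1 epimers. A nickel-catalysed cross-coupling of this α-bromo ketone with the alkenylzirconocene 11 (NiCl2·(MeOCH2CH2OMe), a bis(oxazoline) or bipyridine ligand, THF/diglyme) then comes back to the route at 14. The C1 radical should again be captured trans to O3.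

3. Step 14. Hydride delivery to C6 may be poorly selective or may occur from the inner face. The fallback changes the mode of ring closure and not the reductant, and sets out from 24. If the Luche reduction gives the alcohol with the C6 configuration of the target, the 6R hydroxy ester F5, catalytic K2CO3 in MeOH should close the lactone by intramolecular acyl transfer with retention. This rejoins the route at 27 and leaves out the hydrolysis and the Mitsunobu closure.

**Further compounds**

F1 | step 12 | trimethylsilyl ether of 19 | C[Si](C)(C)O[C@@]1(/C=C/[Si](C)(C)Cc2ccccc2)C=C(C)[C@@H](O[Si](C)(C)C(C)(C)C)C[C@@H]1/C(C)=C/OCc1ccc(OC)cc1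
F2 | step 12 | trimethylsilyl enol ether of 22 (C6=C7, O6 cis to C8) | C[Si](C)(C)O/C1=C\[C@@H]([Si](C)(C)Cc2ccccc2)[C@H](OCc2ccc(OC)cc2)/C(C)=C\C[C@H](O[Si](C)(C)C(C)(C)C)/C(C)=C\1
F3 | step 8 | cross-conjugated trimethylsilyl dienol ether of 6 | C[Si](C)(C)OC1=CC[C@H](O[Si](C)(C)C(C)(C)C)C(C)=C1
F4 | step 8 | (4S)-6-bromo-4-(tert-butyldimethylsilyloxy)-3-methylcyclohex-2-en-1-one (both C6 epimers) | O=C1C=C(C)[C@@H](O[Si](C)(C)C(C)(C)C)CC1Br
F5 | step 14 | (6R)-hydroxy ester, C6 epimer of 25 | O[C@@H]1/C=C(/C)[C@@H](O[Si](C)(C)C(C)(C)C)C/C=C(/C)[C@@H](OCc2ccc(OC)cc2)[C@H]([Si](C)(C)Cc2ccccc2)[C@H]1CC(=O)OCC
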